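Locants follow the chromanone numbering of the target (O1, C2, C3, C4, C4a, C5–C8, C8a); C9 is the exocyclic carbinol carbon and the pendant ring is primed.

## Analysis of the target

- The target 22 is a 2-hydroxychroman-4-one. Ring A is a hexasubstituted benzene (C4a acyl, C5–OH, C6–OMe, C7–OH, C8–CH3, C8a–O1). Ring C is the cyclic hemiacetal of a β-ketoaldehyde, and C3 carries the carbinol C9 with a 4-hydroxyphenyl group.
- There are three contiguous stereocentres, C2 (S), C3 (R) and C9 (S). The C2 hydroxyl is trans to the C3 side chain.
- C2 is a hemiacetal carbon and C3 lies between the C4 ketone and C2, so both can epimerise by ring–chain tautomerism and enolisation. Only C9 is configurationally fixed, and the other two must follow from it.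
- The compound tolerates neither acid nor base. Acid dehydrates the lactol to a chromone and ionises the para-hydroxybenzylic C9–O bond. Base opens the lactol, can cleave C3–C9 by retro-aldol reaction and can form a quinone methide.
- The hard point is regiochemical. The acyl carbon C4a has two ortho oxygens, O5 and the ring oxygen O1 on C8a, which differ only in their neighbours (C6–OMe against C8–CH3). A closure from a ketone with both oxygens free can use either, and an opened lactol with both free can exchange them.
- The strategy rests on the O1–C8a bond. C8a enters as the only halogenated carbon of ring A and O1 is delivered from the side chain, so O1 and O5 are not both free until the last step.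

## Retrosynthetic reasoning

**22 ⇒ 21.** Only the three aryl O–benzyl bonds (O5, O7, O4') are cut. Benzyl ethers are used instead of acetal-type groups because they fall to neutral hydrogenolysis. Any acid able to cleave an aryl acetal would also dehydrate the lactol and ionise C9–O. Keeping O5 blocked to the end means the lactol is formed while only O1 is free.

**21 ⇒ 19.** The C2–OH bond is cut: the lactol is the hydrate of the C2=C3 bond of chromone 19. Forward, aqueous base adds at C2 and opens ring C to dianion 20. Neutralisation recloses through O1, the only free phenol oxygen, so the ring oxygen cannot move to O5. C2 and C3 are created here under thermodynamic control from C9.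

**19 ⇒ 18.** The C9 silyl ether is removed on the chromone, the most robust compound of the endgame, so that no fluoride touches a lactol. The silyl group is needed up to 18 because a free C9 oxygen could itself reach C8a in a six-membered closure and would not survive the enolate steps.

**18 ⇒ 17.** Key disconnection, O1–C8a. Cutting here, and not at O1–C2, turns O1 into the formyl oxygen of the side chain and C8a into an aryl bromide carbon. Ring A then needs only three oxygens, and the place of the fourth is dictated by one bromine. The forward reaction must make an aryl–oxygen bond at a carbon flanked by the acyl group and the C8 methyl group without touching C9.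

**17 ⇒ 15.** The C2–C3 bond is cut. C2 comes in by C-formylation at the only enolisable position of 15, run cold so that the enolate does not expel the β-silyloxy group.

**15 ⇒ 14 ⇒ 13 + 12.** The C4–C4a bond joins the halves. It is made at the aldehyde level (12, then oxidation of 14) because arylmagnesium 13 has two ortho substituents and adds fast only to an aldehyde. The C8a bromine is on the ring before the coupling. Brominating after it would mean substitution ortho to a ketone in competition with the electron-rich pendant ring and an enolisable CH2.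

**13 ⇒ 7 ⇒ 5 ⇒ 3 ⇒ 2 ⇒ 1.** Ring A is bought, not built: 1 already holds O5, O6 and O7. The two positions activated by the flanking oxygens (future C8 and C4a) are functionalised first, C8 with methyl via 3 and 4. The unactivated position para to the methoxy group (future C8a) is brominated last. The two bromines of 7 are told apart by bromine–magnesium exchange, which should occur next to the benzyloxy group.

**12 ⇒ 11 ⇒ 10 ⇒ 9 ⇒ 8.** C9 is set once, by catalytic asymmetric transfer hydrogenation of β-keto ester 9 (from ketone 8 by Claisen condensation). Silylation and partial reduction give 12. No bond to C9 is made or broken afterwards.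

## Alternatives that were turned down

**Alternative 1:** nitrile oxide–enaminone cycloaddition.
- Disconnection: C3–C4 and the bond from C2 to its hydroxyl oxygen, both masked in an isoxazole.
- Forward key step: the ring A nitrile oxide A2 adds to enaminone A3 and the amine is lost, giving the 3-aryl-4-aroylisoxazole A1. In A1 isoxazole C3 is C4, isoxazole C4 is C3, isoxazole C5 with the ring oxygen is C2 with its future hydroxyl, and the aroyl carbonyl is C9.
- For it: one step joins both halves and fixes C2, C3, C4 and C9 in a stable ring. The regiochemistry of such cycloadditions is dependable, and a nitrile oxide with two ortho substituents resists dimerisation. In convergence it is stronger than the chosen route.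
- Against it:
  - Ring A must arrive with all four oxygens. In A1 the two silyloxy groups ortho to the isoxazole (future O1 and O5) are identical, so unmasking leaves either free to close onto C2. This is the ambiguity that must be avoided, and differentiating them lengthens the ring A synthesis.
  - C9 is a ketone and must be reduced enantioselectively late, between an aryl and a heteroaryl group of similar size and beside a reducible N–O bond.
  - N–O cleavage gives a vinylogous amide whose hydrolysis needs acid, and the resulting 2-aroyl-1,3-dicarbonyl is prone to retro-Claisen cleavage.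
- Comparison: the chosen route gives up some convergence but brings C9 in from a simple catalytic ketone reduction and settles O1 against O5 by the position of one bromine.

**Alternative 2:** Moore ring expansion.
- Disconnection: the C4a–C8a bond, with ring A built from a four-membered ring.
- Forward key step: heating cyclobutenone A5 opens it to a dienylketene, and 6π electrocyclisation with tautomerisation gives phenol A4.
- For it: every substituent of ring A is placed by the order of additions to the cyclobutenone. O5, O6 and O7 carry different alkyl groups and O8a is the free phenol next to an unsubstituted C4a. On the O1/O5 question this equals the chosen route. It is arguably stronger in one respect: a free O8a–H beside C4a allows ortho-acylation and direct lactol formation, with no copper step and no chromone hydration.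
- Against it:
  - The ethyl and isopropyl ethers of A4 need strong Lewis acids for cleavage, which the lactol and the C9 carbinol would not survive. Other alkoxy groups mean a different cyclobutenone.
  - A5 itself takes several steps, and C4a must still be acylated with a chain carrying the benzylic silyl ether under Friedel–Crafts or Fries conditions.
- Comparison: the chosen route starts from an arene that already has the three oxygens and needs four steps to finish ring A.

**Alternative 3:** silyloxyfuran–ynone Diels–Alder aromatisation.
- Disconnection: C6–C7 and C8–C8a.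
- Forward key step: furan A7 adds ynone A8 across its 2- and 5-positions, and the oxanorbornadiene opens to phenol A6.
- For it: a pentasubstituted benzene in one step. The regiochemistry follows from polarisation (the nucleophilic furan C5 meets the ynone β-carbon). O8a is free and distinct from O5 (benzyl) and O6 (silyl), so the O1/O5 question is again settled, and C4a is open for acylation.
- Against it:
  - C7 carries an acetyl group that must become oxygen by Baeyer–Villiger oxidation and hydrolysis, and the O6 silyl group must be exchanged for methyl. The ring therefore needs several adjustments before it matches what 1 offers at the outset.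
  - A7 is fragile, and an internal ynone with a methyl terminus is a sluggish dienophile against which vinylogous Michael addition competes.
- Comparison: the chosen route has no redox or protecting-group corrections on ring A and keeps its risk in one late ring closure.

Key step: step 12

Assumption (chemistry): C2 and C3 equilibrate in the free lactol, and the (2S,3R) arrangement of the target, with the C2 hydroxyl trans to the C3 side chain, is taken to be the thermodynamically preferred one relative to the fixed (9S) centre.

Remark: the descriptor at C9 changes between S and R along the route only because C3 changes rank against the aryl carbon in the sequence rule. The geometry at C9 is the same from 10 to 22.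

## Route

Step 1
Reactants: 1 2-methoxyresorcinol (2-methoxybenzene-1,3-diol)
Product: 2 1,3-bis(benzyloxy)-2-methoxybenzene
Conditions: BnBr (2.3 equiv), K2CO3 (3 equiv), DMF, 60 °C
Reagents that add atoms: benzyl bromide, BrCc1ccccc1
Why: Williamson ether synthesis on both phenols; benzyl is chosen because it survives organometallic, basic and copper steps and is removed at the end without acid or base.

Step 2
Reactants: 2 1,3-bis(benzyloxy)-2-methoxybenzene
Product: 3 1,3-bis(benzyloxy)-4-bromo-2-methoxybenzene
Conditions: NBS (1.0 equiv), MeCN, 0 °C, dark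
Reagents that add atoms: N-bromosuccinimide, O=C1CCC(=O)N1Br
Why: Electrophilic aromatic bromination; C4 (equivalent to C6) is ortho to one benzyloxy group and para to the other, whereas C5 is activated only by the twisted central methoxy group, so one bromine should enter at C4.

Step 3
Reactants: 3 1,3-bis(benzyloxy)-4-bromo-2-methoxybenzene
Product: 5 1,3-bis(benzyloxy)-2-methoxy-4-methylbenzene, via aryllithium 4 (not isolated)
Conditions: n-BuLi (1.05 equiv), THF, −78 °C, 15 min; MeI (3 equiv), −78 °C → rt
Reagents that add atoms: iodomethane, CI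
Why: Bromine–lithium exchange followed by SN2 methylation of the aryllithium; the exchange is fast at −78 °C, where the benzylic CH2 groups of the ethers are not deprotonated; this methyl becomes C8–CH3.

Step 4
Reactants: 5 1,3-bis(benzyloxy)-2-methoxy-4-methylbenzene
Product: 7 1,3-bis(benzyloxy)-4,5-dibromo-2-methoxy-6-methylbenzene, via monobromide 6 (not isolated)
Conditions: Br2 (2.2 equiv), NaOAc (3 equiv), AcOH/CH2Cl2, 0 °C → rt, dark
Reagents that add atoms: bromine, BrBr
Why: Twofold electrophilic aromatic bromination; the first bromine takes the position ortho and para to the benzyloxy groups (6, future C4a), the second the only ring position left (future C8a), para to the methoxy group and ortho to the methyl group; NaOAc traps HBr so the benzyl ethers are not cleaved.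

Step 5
Reactants: 8 1-[4-(benzyloxy)phenyl]ethan-1-one (4'-(benzyloxy)acetophenone, the commercial benzyl ether of 4'-hydroxyacetophenone)
Product: 9 methyl 3-[4-(benzyloxy)phenyl]-3-oxopropanoate
Conditions: NaH (2.5 equiv), (MeO)2CO (3 equiv), THF, reflux; aq HCl, 0 °C
Reagents that add atoms: dimethyl carbonate, COC(=O)OC
Why: Crossed Claisen condensation of the methyl ketone enolate with a non-enolisable carbonate, driven by deprotonation of the β-keto ester; the new ester carbon becomes C4.

Step 6
Reactants: 9 methyl 3-[4-(benzyloxy)phenyl]-3-oxopropanoate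
Product: 10 methyl (3S)-3-[4-(benzyloxy)phenyl]-3-hydroxypropanoate
Conditions: RuCl(p-cymene)[(S,S)-TsDPEN] (1 mol %), HCO2H/Et3N (5:2), DMF, 40 °C
Reagents that add atoms: none
Why: Noyori asymmetric transfer hydrogenation of an aryl ketone; hydride and proton are passed in an outer-sphere six-membered transition state with the aryl group beside the η6-arene, which with the (S,S)-ligand should give the (S)-carbinol, the future C9; the benzyl ether is inert to this catalyst.

Step 7
Reactants: 10 methyl (3S)-3-[4-(benzyloxy)phenyl]-3-hydroxypropanoate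
Product: 11 methyl (3S)-3-[4-(benzyloxy)phenyl]-3-[(tert-butyldimethylsilyl)oxy]propanoate
Conditions: TBSCl (1.3 equiv), imidazole (2.5 equiv), DMF, rt
Reagents that add atoms: tert-butyldimethylsilyl chloride, CC(C)(C)[Si](C)(C)Cl
Why: Silylation of the secondary alcohol through the N-silylimidazolium; the silyl ether blocks retro-aldol and O-arylation pathways later and does not touch the C9–O bond.

Step 8
Reactants: 11 methyl (3S)-3-[4-(benzyloxy)phenyl]-3-[(tert-butyldimethylsilyl)oxy]propanoate
Product: 12 (3S)-3-[4-(benzyloxy)phenyl]-3-[(tert-butyldimethylsilyl)oxy]propanal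
Conditions: i-Bu2AlH (1.1 equiv), CH2Cl2, −78 °C; MeOH, aq KNaC4H4O6
Reagents that add atoms: none
Why: Partial reduction of the ester; the tetrahedral aluminium hemiacetal is stable at −78 °C and releases the aldehyde only on work-up, and these non-basic conditions do not eliminate the β-silyloxy group.

Step 9
Reactants: 7 1,3-bis(benzyloxy)-4,5-dibromo-2-methoxy-6-methylbenzene; 12 (3S)-3-[4-(benzyloxy)phenyl]-3-[(tert-butyldimethylsilyl)oxy]propanal
Product: 14 (1RS,3S)-1-[2,4-bis(benzyloxy)-6-bromo-3-methoxy-5-methylphenyl]-3-[4-(benzyloxy)phenyl]-3-[(tert-butyldimethylsilyl)oxy]propan-1-ol, via arylmagnesium chloride 13 (not isolated)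
Conditions: i-PrMgCl·LiCl (1.1 equiv), THF, −15 °C, 1 h; 12, −15 → 0 °C; aq NH4Cl
Reagents that add atoms: none
Why: Regioselective bromine–magnesium exchange and Grignard addition; the magnesium should go to the carbon beside the benzyloxy group, whose oxygen stabilises the aryl anion inductively and by coordination, whereas the other bromine sits beside the donating methyl group; the 2-bromoarylmagnesium is kept at or below 0 °C to avoid aryne formation, and the new carbinol centre is destroyed in step 10.

Step 10
Reactants: 14 (1RS,3S)-1-[2,4-bis(benzyloxy)-6-bromo-3-methoxy-5-methylphenyl]-3-[4-(benzyloxy)phenyl]-3-[(tert-butyldimethylsilyl)oxy]propan-1-ol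
Product: 15 (3S)-1-[2,4-bis(benzyloxy)-6-bromo-3-methoxy-5-methylphenyl]-3-[4-(benzyloxy)phenyl]-3-[(tert-butyldimethylsilyl)oxy]propan-1-one
Conditions: Dess–Martin periodinane (1.3 equiv), pyridine (3 equiv), CH2Cl2, 0 °C → rt
Reagents that add atoms: none
Why: Dess–Martin oxidation of a hindered benzylic alcohol under buffered, non-basic conditions, which leave the silyl ether, the benzyl ethers and the aryl bromide alone and give no β-elimination.

Step 11
Reactants: 15 (3S)-1-[2,4-bis(benzyloxy)-6-bromo-3-methoxy-5-methylphenyl]-3-[4-(benzyloxy)phenyl]-3-[(tert-butyldimethylsilyl)oxy]propan-1-one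
Product: 17 (2Z)-1-[2,4-bis(benzyloxy)-6-bromo-3-methoxy-5-methylphenyl]-2-{(R)-[4-(benzyloxy)phenyl][(tert-butyldimethylsilyl)oxy]methyl}-3-hydroxyprop-2-en-1-one, via lithium enolate 16 (not isolated)
Conditions: LiN(SiMe3)2 (1.2 equiv), THF, −78 °C; HCO2CH2CF3 (2 equiv), −78 → −40 °C; AcOH, −78 °C; used crude
Reagents that add atoms: 2,2,2-trifluoroethyl formate, O=COCC(F)(F)F
Why: Crossed Claisen C-formylation of the only enolisable position; the activated formate reacts with the lithium enolate at −78 °C, where a β-silyloxy enolate does not eliminate, and the released trifluoroethoxide deprotonates the product, which is isolated as the hydrogen-bonded hydroxymethylene ketone.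

Step 12
Reactants: 17 (2Z)-1-[2,4-bis(benzyloxy)-6-bromo-3-methoxy-5-methylphenyl]-2-{(R)-[4-(benzyloxy)phenyl][(tert-butyldimethylsilyl)oxy]methyl}-3-hydroxyprop-2-en-1-one
Product: 18 5,7-bis(benzyloxy)-3-{(R)-[4-(benzyloxy)phenyl][(tert-butyldimethylsilyl)oxy]methyl}-6-methoxy-8-methyl-4H-chromen-4-one
Conditions: CuI (10 mol %), 1,10-phenanthroline (20 mol %), Cs2CO3 (2 equiv), 4 Å molecular sieves, 1,4-dioxane, 90 °C
Reagents that add atoms: none
Why: Intramolecular Ullmann-type C–O coupling. Cs2CO3 deprotonates the hydroxymethylene ketone, the enolate binds phenanthroline-ligated monovalent copper through the formyl oxygen, oxidative addition into the C8a–Br bond gives a trivalent copper aryl in a seven-membered cupracycle, and C–O reductive elimination forms O1–C8a and returns monovalent copper. The closest known reaction type is the CuI-catalysed cyclisation of 1-(2-haloaryl)-1,3-dicarbonyl compounds to chromones. Ring C closes in a six-membered mode that is formally 6-exo-trig, the oxygen attacking an sp2 carbon whose leaving group lies outside the new ring. No stereocentre is formed, and C9 has no hydrogen that carbonate can remove, so it keeps its configuration. The selectivity needed is one of site: only the formyl oxygen can reach C8a in a six-membered ring (the ketone oxygen or C3 would give four-membered rings), the C9 oxygen, which could also close a six-membered ring, is silylated, O5 is benzylated, and C8a is the only halogenated carbon of ring A. The enolate is delocalised, so the alkene geometry of 17 is not critical.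

Step 13
Reactants: 18 5,7-bis(benzyloxy)-3-{(R)-[4-(benzyloxy)phenyl][(tert-butyldimethylsilyl)oxy]methyl}-6-methoxy-8-methyl-4H-chromen-4-one
Product: 19 5,7-bis(benzyloxy)-3-{(R)-[4-(benzyloxy)phenyl](hydroxy)methyl}-6-methoxy-8-methyl-4H-chromen-4-one
Conditions: Bu4NF (3 equiv), AcOH (3 equiv), THF, rt
Reagents that add atoms: none
Why: Fluoride-mediated desilylation buffered with acetic acid; at the chromone stage there is no lactol to dehydrate and no carbanion-stabilising group at C3 that would allow retro-aldol cleavage, and the buffered medium does not ionise the C9–O bond.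

Step 14
Reactants: 19 5,7-bis(benzyloxy)-3-{(R)-[4-(benzyloxy)phenyl](hydroxy)methyl}-6-methoxy-8-methyl-4H-chromen-4-one
Product: 21 (2S,3R)-5,7-bis(benzyloxy)-3-{(S)-[4-(benzyloxy)phenyl](hydroxy)methyl}-2-hydroxy-6-methoxy-8-methyl-2,3-dihydro-4H-chromen-4-one, via ring-opened dilithium salt 20 (not isolated)
Conditions: LiOH·H2O (3 equiv), THF/H2O (3:1), 0 °C → rt; AcOH (3 equiv), pH 7 phosphate buffer, 0 °C
Reagents that add atoms: lithium hydroxide, [Li+].[OH-]
Why: Oxa-Michael addition of hydroxide at C2 and retro-oxa-Michael opening give dianion 20, whose enolate charge blocks retro-aldol cleavage at C3–C9; on neutralisation the only free phenol, O1–H, adds to the aldehyde, so the ring oxygen cannot change place with the benzylated O5 (no Wessely–Moser-type isomerisation). C2 and C3 are set here under thermodynamic control from C9 and should settle as the trans (2S,3R) lactol; the pH is kept at 6–7 because acid would dehydrate the lactol back to 19.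

Step 15
Reactants: 21 (2S,3R)-5,7-bis(benzyloxy)-3-{(S)-[4-(benzyloxy)phenyl](hydroxy)methyl}-2-hydroxy-6-methoxy-8-methyl-2,3-dihydro-4H-chromen-4-one
Product: 22 (2S,3R)-2,5,7-trihydroxy-3-[(S)-hydroxy(4-hydroxyphenyl)methyl]-6-methoxy-8-methyl-2,3-dihydro-4H-chromen-4-one (CNP0141808.1)
Conditions: H2 (1 atm), 10% Pd/C, EtOAc, rt; filtration, evaporation below 30 °C
Reagents that add atoms: none
Why: Hydrogenolysis of three aryl benzyl ethers under neutral conditions; the lactol, the hindered hydrogen-bonded aryl ketone and the secondary benzylic alcohol should survive if the reaction is stopped at full debenzylation. O5 is freed only now, in a neutral aprotic medium, so exchange of O1 and O5 through the open form is not promoted.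

## Compound list

1 | 2-methoxyresorcinol | COc1c(O)cccc1O | starting material
2 | 1,3-bis(benzyloxy)-2-methoxybenzene | COc1c(OCc2ccccc2)cccc1OCc1ccccc1 | intermediate
3 | 1,3-bis(benzyloxy)-4-bromo-2-methoxybenzene | COc1c(OCc2ccccc2)ccc(Br)c1OCc1ccccc1 | intermediate
4 | [2,4-bis(benzyloxy)-3-methoxyphenyl]lithium | COc1c(OCc2ccccc2)ccc([Li])c1OCc1ccccc1 | intermediate (not isolated)
5 | 1,3-bis(benzyloxy)-2-methoxy-4-methylbenzene | COc1c(OCc2ccccc2)ccc(C)c1OCc1ccccc1 | intermediate
6 | 1,3-bis(benzyloxy)-4-bromo-2-methoxy-6-methylbenzene | COc1c(OCc2ccccc2)c(Br)cc(C)c1OCc1ccccc1 | intermediate (not isolated)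
7 | 1,3-bis(benzyloxy)-4,5-dibromo-2-methoxy-6-methylbenzene | COc1c(OCc2ccccc2)c(Br)c(Br)c(C)c1OCc1ccccc1 | intermediate
8 | 1-[4-(benzyloxy)phenyl]ethan-1-one | CC(=O)c1ccc(OCc2ccccc2)cc1 | starting material
9 | methyl 3-[4-(benzyloxy)phenyl]-3-oxopropanoate | COC(=O)CC(=O)c1ccc(OCc2ccccc2)cc1 | intermediate
10 | methyl (3S)-3-[4-(benzyloxy)phenyl]-3-hydroxypropanoate | COC(=O)C[C@H](O)c1ccc(OCc2ccccc2)cc1 | intermediate
11 | methyl (3S)-3-[4-(benzyloxy)phenyl]-3-[(tert-butyldimethylsilyl)oxy]propanoate | COC(=O)C[C@H](O[Si](C)(C)C(C)(C)C)c1ccc(OCc2ccccc2)cc1 | intermediate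
12 | (3S)-3-[4-(benzyloxy)phenyl]-3-[(tert-butyldimethylsilyl)oxy]propanal | O=CC[C@H](O[Si](C)(C)C(C)(C)C)c1ccc(OCc2ccccc2)cc1 | intermediate
13 | [2,4-bis(benzyloxy)-6-bromo-3-methoxy-5-methylphenyl]magnesium chloride | COc1c(OCc2ccccc2)c([Mg]Cl)c(Br)c(C)c1OCc1ccccc1 | intermediate (not isolated)
14 | (1RS,3S)-1-[2,4-bis(benzyloxy)-6-bromo-3-methoxy-5-methylphenyl]-3-[4-(benzyloxy)phenyl]-3-[(tert-butyldimethylsilyl)oxy]propan-1-ol | COc1c(OCc2ccccc2)c(C(O)C[C@H](O[Si](C)(C)C(C)(C)C)c2ccc(OCc3ccccc3)cc2)c(Br)c(C)c1OCc1ccccc1 | intermediate
15 | (3S)-1-[2,4-bis(benzyloxy)-6-bromo-3-methoxy-5-methylphenyl]-3-[4-(benzyloxy)phenyl]-3-[(tert-butyldimethylsilyl)oxy]propan-1-one | COc1c(OCc2ccccc2)c(C(=O)C[C@H](O[Si](C)(C)C(C)(C)C)c2ccc(OCc3ccccc3)cc2)c(Br)c(C)c1OCc1ccccc1 | intermediate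
16 | lithium enolate of 15 (alkene geometry not defined) | [Li+].[O-]C(=C[C@H](O[Si](C)(C)C(C)(C)C)c1ccc(OCc2ccccc2)cc1)c1c(Br)c(C)c(OCc2ccccc2)c(OC)c1OCc1ccccc1 | intermediate (not isolated)
17 | (2Z)-1-[2,4-bis(benzyloxy)-6-bromo-3-methoxy-5-methylphenyl]-2-{(R)-[4-(benzyloxy)phenyl][(tert-butyldimethylsilyl)oxy]methyl}-3-hydroxyprop-2-en-1-one | O/C=C(/[C@H](O[Si](C)(C)C(C)(C)C)c1ccc(OCc2ccccc2)cc1)C(=O)c1c(Br)c(C)c(OCc2ccccc2)c(OC)c1OCc1ccccc1 | intermediate
18 | 5,7-bis(benzyloxy)-3-{(R)-[4-(benzyloxy)phenyl][(tert-butyldimethylsilyl)oxy]methyl}-6-methoxy-8-methyl-4H-chromen-4-one | COc1c(OCc2ccccc2)c(C)c2occ([C@H](O[Si](C)(C)C(C)(C)C)c3ccc(OCc4ccccc4)cc3)c(=O)c2c1OCc1ccccc1 | intermediate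
19 | 5,7-bis(benzyloxy)-3-{(R)-[4-(benzyloxy)phenyl](hydroxy)methyl}-6-methoxy-8-methyl-4H-chromen-4-one | COc1c(OCc2ccccc2)c(C)c2occ([C@H](O)c3ccc(OCc4ccccc4)cc3)c(=O)c2c1OCc1ccccc1 | intermediate
20 | dilithium salt of (2Z)-1-[2,4-bis(benzyloxy)-6-hydroxy-3-methoxy-5-methylphenyl]-2-{(R)-[4-(benzyloxy)phenyl](hydroxy)methyl}-3-hydroxyprop-2-en-1-one | [Li+].[Li+].[O-]/C=C(/[C@H](O)c1ccc(OCc2ccccc2)cc1)C(=O)c1c([O-])c(C)c(OCc2ccccc2)c(OC)c1OCc1ccccc1 | intermediate (not isolated)
21 | (2S,3R)-5,7-bis(benzyloxy)-3-{(S)-[4-(benzyloxy)phenyl](hydroxy)methyl}-2-hydroxy-6-methoxy-8-methyl-2,3-dihydro-4H-chromen-4-one | COc1c(OCc2ccccc2)c(C)c2c(c1OCc1ccccc1)C(=O)[C@H]([C@H](O)c1ccc(OCc3ccccc3)cc1)[C@@H](O)O2 | intermediate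
22 | (2S,3R)-2,5,7-trihydroxy-3-[(S)-hydroxy(4-hydroxyphenyl)methyl]-6-methoxy-8-methyl-2,3-dihydro-4H-chromen-4-one | COc1c(O)c(C)c2c(c1O)C(=O)[C@H]([C@H](O)c1ccc(O)cc1)[C@@H](O)O2 | target

## Step count and least certain steps

Total: 15 steps. Longest linear sequence: 11 steps (1 → 22 through steps 1–4 and 9–15). The side branch 8 → 12 has 4 steps.

**Step 12 (key step).** Oxidative addition may be slow at a bromide flanked by the acyl group and the C8 methyl group. At the temperature then needed, 17 may lose its formyl group by retro-Claisen cleavage with carbonate and traces of water, lose silanol across C3–C9, or undergo protodebromination. Fallback: the C8a–Br bond is turned into C8a–OH before C2 is introduced. Setting out from 15, Miyaura borylation (Pd(OAc)2, SPhos, B2pin2, KOAc, dioxane, 90 °C) should give the pinacol boronate F1. Oxidation (NaBO3·4H2O, THF/H2O) should give the phenol F2. Condensation with Me2NCH(OMe)2 (toluene, 80 °C) should give the enaminone F3, which cyclises with AcOH, losing dimethylamine, to 18, where the route is rejoined. O1 still enters at the carbon that carried bromine, so the O1/O5 assignment is kept.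

**Step 14.** The electron-rich, 3-substituted chromone 19 may add hydroxide only on warming. Loss of the formyl carbon from 20 by retro-Claisen cleavage then competes, and careless neutralisation leads to dehydration back to 19 or to retro-aldol cleavage of the neutral lactol. Fallback: the lactol is made without passing a chromone. Setting out from 15 and going through the phenol F2 (made as described for step 12), C-formylation of the phenoxide enolate (LiN(SiMe3)2, 2.2 equiv, HCO2CH2CF3, THF, −78 °C) should give directly the silylated lactol F4 by hemiacetal closure. Bu4NF/AcOH then removes the silyl group and the route is rejoined at 21.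

**Step 11.** The enolate 16 may expel the β-silyloxy group if formylation is slow, O-formylation may compete, and 17 may lose silanol on silica. Fallback: from 15, condensation with t-BuOCH(NMe2)2 (toluene, 70 °C, no enolate involved) should give the bromo enaminone F5. Hydrolysis in buffered aqueous THF (AcOH/NaOAc) releases dimethylamine and gives 17.

**Step 4.** The second bromination is at a position that neither benzyloxy group activates and that is ortho to the first bromine. It may be slow, and forcing it risks benzylic bromination or ether cleavage. Fallback: the last position is activated by an amino group. From 5, nitration at the activated position (Cu(NO3)2·3H2O, Ac2O, 0 °C) should give the nitroarene F6 and reduction (Fe, NH4Cl, EtOH/H2O) the aniline F7. NBS then brominates ortho to nitrogen to give the bromoaniline F8, and Sandmeyer iodination (NaNO2, H2SO4; KI) gives the bromo iodide F9. Iodine–magnesium exchange (i-PrMgCl·LiCl, −40 °C) occurs only at iodine and gives 13, where the route is rejoined. This also removes any doubt about the site of exchange in step 9.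

**Step 15.** Over-reduction is the main danger: hydrogenolysis of the C9–O bond once O4' is free. A slow reaction could also allow ring–chain equilibration that exchanges O1 and O5. Fallback: C9 stays silylated during hydrogenolysis. From 18, hydration as in step 14 with the silyl ether in place should give the silylated lactol F4. Hydrogenolysis (H2, Pd/C, EtOAc) should then give the silylated triphenol F10, whose benzylic silyl ether resists C–O hydrogenolysis. HF·pyridine buffered with pyridine (THF, 0 °C) should then give 22.

## Further compounds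

F1 | step 12 | (3S)-1-[2,4-bis(benzyloxy)-3-methoxy-5-methyl-6-(4,4,5,5-tetramethyl-1,3,2-dioxaborolan-2-yl)phenyl]-3-[4-(benzyloxy)phenyl]-3-[(tert-butyldimethylsilyl)oxy]propan-1-one | COc1c(OCc2ccccc2)c(C(=O)C[C@H](O[Si](C)(C)C(C)(C)C)c2ccc(OCc3ccccc3)cc2)c(B2OC(C)(C)C(C)(C)O2)c(C)c1OCc1ccccc1
F2 | step 12 | (3S)-1-[2,4-bis(benzyloxy)-6-hydroxy-3-methoxy-5-methylphenyl]-3-[4-(benzyloxy)phenyl]-3-[(tert-butyldimethylsilyl)oxy]propan-1-one | COc1c(OCc2ccccc2)c(C(=O)C[C@H](O[Si](C)(C)C(C)(C)C)c2ccc(OCc3ccccc3)cc2)c(O)c(C)c1OCc1ccccc1
F3 | step 12 | 1-[2,4-bis(benzyloxy)-6-hydroxy-3-methoxy-5-methylphenyl]-2-{(R)-[4-(benzyloxy)phenyl][(tert-butyldimethylsilyl)oxy]methyl}-3-(dimethylamino)prop-2-en-1-one | CN(C)C=C([C@H](O[Si](C)(C)C(C)(C)C)c1ccc(OCc2ccccc2)cc1)C(=O)c1c(O)c(C)c(OCc2ccccc2)c(OC)c1OCc1ccccc1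
F4 | step 14 | 5,7-bis(benzyloxy)-3-{(S)-[4-(benzyloxy)phenyl][(tert-butyldimethylsilyl)oxy]methyl}-2-hydroxy-6-methoxy-8-methyl-2,3-dihydro-4H-chromen-4-one (mixture at C2 and C3) | COc1c(OCc2ccccc2)c(C)c2c(c1OCc1ccccc1)C(=O)C([C@H](O[Si](C)(C)C(C)(C)C)c1ccc(OCc3ccccc3)cc1)C(O)O2
F5 | step 11 | 1-[2,4-bis(benzyloxy)-6-bromo-3-methoxy-5-methylphenyl]-2-{(R)-[4-(benzyloxy)phenyl][(tert-butyldimethylsilyl)oxy]methyl}-3-(dimethylamino)prop-2-en-1-one | CN(C)C=C([C@H](O[Si](C)(C)C(C)(C)C)c1ccc(OCc2ccccc2)cc1)C(=O)c1c(Br)c(C)c(OCc2ccccc2)c(OC)c1OCc1ccccc1
F6 | step 4 | 1,3-bis(benzyloxy)-2-methoxy-4-methyl-6-nitrobenzene | COc1c(OCc2ccccc2)c([N+](=O)[O-])cc(C)c1OCc1ccccc1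
F7 | step 4 | 2,4-bis(benzyloxy)-3-methoxy-5-methylaniline | COc1c(OCc2ccccc2)c(N)cc(C)c1OCc1ccccc1
F8 | step 4 | 2,4-bis(benzyloxy)-6-bromo-3-methoxy-5-methylaniline | COc1c(OCc2ccccc2)c(N)c(Br)c(C)c1OCc1ccccc1
F9 | step 4 | 1,3-bis(benzyloxy)-5-bromo-4-iodo-2-methoxy-6-methylbenzene | COc1c(OCc2ccccc2)c(I)c(Br)c(C)c1OCc1ccccc1
F10 | step 15 | 3-{(S)-[(tert-butyldimethylsilyl)oxy](4-hydroxyphenyl)methyl}-2,5,7-trihydroxy-6-methoxy-8-methyl-2,3-dihydro-4H-chromen-4-one (mixture at C2 and C3) | COc1c(O)c(C)c2c(c1O)C(=O)C([C@H](O[Si](C)(C)C(C)(C)C)c1ccc(O)cc1)C(O)O2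
A1 | alternative 1 | (4-{[tert-butyl(dimethyl)silyl]oxy}phenyl)[3-(2,4,6-tris{[tert-butyl(dimethyl)silyl]oxy}-3-methoxy-5-methylphenyl)isoxazol-4-yl]methanone | O=C(c1ccc(O[Si](C)(C)C(C)(C)C)cc1)c1conc1-c1c(O[Si](C)(C)C(C)(C)C)c(OC)c(O[Si](C)(C)C(C)(C)C)c(C)c1O[Si](C)(C)C(C)(C)C
A2 | alternative 1 | 2,4,6-tris{[tert-butyl(dimethyl)silyl]oxy}-3-methoxy-5-methylbenzonitrile oxide | [O-][N+]#Cc1c(O[Si](C)(C)C(C)(C)C)c(OC)c(O[Si](C)(C)C(C)(C)C)c(C)c1O[Si](C)(C)C(C)(C)C
A3 | alternative 1 | (2E)-1-(4-{[tert-butyl(dimethyl)silyl]oxy}phenyl)-3-(dimethylamino)prop-2-en-1-one | CN(C)/C=C/C(=O)c1ccc(O[Si](C)(C)C(C)(C)C)cc1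
A4 | alternative 2 | 5-ethoxy-4-methoxy-2-methyl-3-(propan-2-yloxy)phenol | COc1c(OC(C)C)c(C)c(O)cc1OCC
A5 | alternative 2 | 4-(1-ethoxyethenyl)-4-methoxy-2-methyl-3-(propan-2-yloxy)cyclobut-2-en-1-one | C=C(OCC)C1(OC)C(OC(C)C)=C(C)C1=O
A6 | alternative 3 | 1-{3-(benzyloxy)-2-[(tert-butyldimethylsilyl)oxy]-5-hydroxy-6-methylphenyl}ethan-1-one | CC(=O)c1c(C)c(O)cc(OCc2ccccc2)c1O[Si](C)(C)C(C)(C)C
A7 | alternative 3 | 3-(benzyloxy)-2-[(tert-butyldimethylsilyl)oxy]furan | CC(C)(C)[Si](C)(C)Oc1occc1OCc1ccccc1
A8 | alternative 3 | pent-3-yn-2-one | CC#CC(C)=O
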